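- In a one-step world substrate would turn straight into target and the two readings would add up to the charge. In Friday's flask, the one I am handing over, they add up to 75.9% at 25.0 s, so I keep one step for the loss of substrate and give it up for target.

| flask | substrate | remark | time |
|---|---|---|---|
| Friday's | 1 M | the very flask that is asked about, followed so far |  |
| Wednesday's | 2 M | run made earlier |  |
| flask | 1.0 M |  | 2.0 min |

| run | time / s | target / % | substrate / % |
|---|---|---|---|
| Friday's | 10.0 | 5.9 | 77.5 |
| Friday's | 15.0 | 13.1 | 65.3 |
| Friday's | 20.0 | 17.9 | 58.7 |
| Friday's | 25.0 | 23.8 | 52.1 |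
| Wednesday's | 10.0 | 7.3 | 76.9 |
| Wednesday's | 15.0 | 13.9 | 67.1 |
| Wednesday's | 20.0 | 17.5 | 56.5 |
| Wednesday's | 30.0 | 28.6 | 44.6 |
| Wednesday's | 40.0 | 37.3 | 32.3 |
| Wednesday's | 50.0 | 43.2 | 26.7 |

(standard deviation of a reading: 1 percentage point)

- a reading or a percentage of target counts all its forms, free or not

* amount of target in percent of the substrate charged, at 12 s, 40 s, 80 s and 2.0 min

- Going to logarithms, I carry 88.3 s, read from Friday's last substrate reading: the decade time, in which first-order substrate falls by one power of ten.
- When you come at 2.0 min, I expect substrate at 4.37% in Friday's flask.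
- Do not stop it at 80 s: that is shorter than one decade time, so I reckon substrate still at 12.4%.
- For target I take Wednesday's last readings, 0.589 of target per unit of substrate spent, and hold that ratio, which gives my own 56.4% at 2.0 min.
- The forecast gives 8.3%, 37.3%, 58% and 65% at the four times, with “about 30% of the substrate lost to something that never becomes target”; my figure at 2.0 min is lower.

Friday's flask gives target at 9.62%, 34.9%, 52.4% and 57.9%.

    intermediate ⇌ isomer of the product (K = 3.00, k = 0.0210 s⁻¹)
    substrate → intermediate (k = 0.0260 s⁻¹)
    crystals ⇌ target, rate k3*(cs3 - [target]) while solid is left; crystals form when [target] > cs3 (solubility = 0.320 M, k = 0.920 s⁻¹)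
    intermediate ⇌ target (K = 3.30, k = 0.0990 s⁻¹)
    substrate + intermediate → side product (k = 0.00600 M⁻¹ s⁻¹)

- Substrate in Friday's flask stands at 4.02% after 2.00 min against my 4.37%, and carried to Wednesday's run the decade time gives 27.1% at 50.0 s, where 26.7% was read. In Friday's flask at 2.00 min, counting the forward rate of each step alone, intermediate goes to target 4.7 times as fast as to isomer of the product, which stands at 22.0%.

The earlier runs and the new flask stem from a simulated flask with constants of no real substance; noise was put on by code.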